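**Plan**

- Numbering follows the target SMILES (C1 … O27). The enabling feature is that, in the oxabicyclo[2.2.2]octane (C12, C13, C14, C17, O19, C20 with the bridge C23–C24), C20 is tied to C23 by C21–C22. The cage is therefore the [4+2] adduct of a 2H-pyran (O19, C20, C12, C13, C14, C17) and an alkene hung from C20.
- Retrosynthesis: cut C6–C8 (Claisen) and C26–C2 (alkenyl–aldehyde coupling) to remove C1–C6; open the O11–C9 lactone; cut C12–C23 and C17–C24 (Diels–Alder); cut O19–C17 and C13–C14 of the pyran (methyl acetoacetate plus a chloromethyl ketone); cut C8–C20 and O19–C20 back to a butyrolactone made from pent-4-ynoic acid.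
- Forward ring order: butyrolactone template (C12, C20, C21, C26) → 2H-pyran-3(4H)-one → silylene-bridged silyl dienol ether → cycloaddition (cyclopentane and carbocyclic six-membered ring) → γ-lactone → eight-membered ring by Dieckmann closure.
- Stereochemistry: C21 by Evans alkylation; C20 by trans alkylation of the lactone enolate; C12, C17, C23, C24 in the cycloaddition (tether face, E-alkene, oxidation with retention); C14 by hydroxyl-directed hydrogenation; C4 by Evans alkylation; C2 by base equilibration on the closed ring.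

Key step: step 13

Remark: the target is taken as the enol tautomer drawn in its SMILES. Enolates, alkoxides and organometallic forms of a numbered compound that arise in the flask are treated as that compound; neutral covalent intermediates of two-stage steps carry their own numbers. O27 is the oxygen on C26 throughout.

**Route**

Step 1
Reactants: 1 pent-4-ynoic acid; 2 (4S)-4-benzyl-1,3-oxazolidin-2-one
Product: 3 (4S)-4-benzyl-3-(pent-4-ynoyl)-1,3-oxazolidin-2-one
Conditions: DCC, DMAP (cat.), CH2Cl2, 0 → 25 °C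
Reagents that add atoms: none
Why: Carbodiimide/DMAP N-acylation (Steglich type) attaches the auxiliary that will control C21.

Step 2
Reactants: 3 (4S)-4-benzyl-3-(pent-4-ynoyl)-1,3-oxazolidin-2-one; 4 tert-butyl bromoacetate
Product: 5 tert-butyl (3R)-3-{[(4S)-4-benzyl-2-oxo-1,3-oxazolidin-3-yl]carbonyl}hex-5-ynoate
Conditions: NaHMDS, THF, −78 °C; then 4, −78 → −30 °C
Reagents that add atoms: none
Why: Evans alkylation, in which the chelated Z enolate (the imide is far more acidic than the alkyne C–H) is alkylated on the face away from the benzyl group, which sets C21.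

Step 3
Reactants: 5 tert-butyl (3R)-3-{[(4S)-4-benzyl-2-oxo-1,3-oxazolidin-3-yl]carbonyl}hex-5-ynoate
Product: 7 (4R)-4-(prop-2-yn-1-yl)oxolan-2-one, via tert-butyl (3R)-3-(hydroxymethyl)hex-5-ynoate 6 (not isolated)
Conditions: LiBH4, MeOH (1 equiv), THF, 0 °C; then TsOH·H2O (cat.), PhMe, 60 °C
Reagents that add atoms: none
Why: Reductive cleavage of the imide gives the primary alcohol (C26) without touching the tert-butyl ester, and acid-catalysed transesterification then closes the γ-lactone (C12, C20, C21, C26).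

Step 4
Reactants: 7 (4R)-4-(prop-2-yn-1-yl)oxolan-2-one
Product: 8 (3R,4S)-3-hydroxy-4-(prop-2-yn-1-yl)oxolan-2-one
Conditions: NaHMDS, THF, −78 °C; then 2-(benzenesulfonyl)-3-phenyloxaziridine, −78 °C
Reagents that add atoms: 2-(benzenesulfonyl)-3-phenyloxaziridine, O=S(=O)(c1ccccc1)N1OC1c1ccccc1
Why: Davis oxidation of the lactone enolate (a silazide base leaves the alkyne C–H alone) brings in O19 anti to the C21 side chain; this C20 configuration is provisional because step 6 re-enolises the centre.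

Step 5
Reactants: 8 (3R,4S)-3-hydroxy-4-(prop-2-yn-1-yl)oxolan-2-one
Product: 9 (3R,4S)-4-(prop-2-yn-1-yl)-3-(triethylsilyloxy)oxolan-2-one
Conditions: Et3SiCl, imidazole, DMF, 0 → 25 °C
Reagents that add atoms: chlorotriethylsilane, CC[Si](Cl)(CC)CC
Why: Routine silylation; the TES ether survives the next enolisation and falls to mild acid in step 10.

Step 6
Reactants: 9 (3R,4S)-4-(prop-2-yn-1-yl)-3-(triethylsilyloxy)oxolan-2-one; 4 tert-butyl bromoacetate
Product: 10 tert-butyl 2-[(3S,4S)-2-oxo-4-(prop-2-yn-1-yl)-3-(triethylsilyloxy)oxolan-3-yl]acetate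
Conditions: KHMDS, THF/DMPU, −78 °C; then 4, −78 → −40 °C
Reagents that add atoms: none
Why: Alkylation of the α-silyloxy lactone enolate anti to the C21 propargyl group (1,2-induction in a butyrolactone enolate) puts C8 trans and O19 cis to C22 and so sets the quaternary C20.

Step 7
Reactants: 10 tert-butyl 2-[(3S,4S)-2-oxo-4-(prop-2-yn-1-yl)-3-(triethylsilyloxy)oxolan-3-yl]acetate
Product: 12 tert-butyl (3S,4S)-3-[methoxy(methyl)carbamoyl]-3-(triethylsilyloxy)-4-[(triethylsilyloxy)methyl]hept-6-ynoate, via tert-butyl (3S,4S)-4-(hydroxymethyl)-3-[methoxy(methyl)carbamoyl]-3-(triethylsilyloxy)hept-6-ynoate 11 (not isolated)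
Conditions: MeNHOMe·HCl, Me3Al, CH2Cl2, 0 → 25 °C; then Et3SiCl, imidazole, DMF, 0 °C
Reagents that add atoms: N,O-dimethylhydroxylamine hydrochloride, CNOC.Cl; chlorotriethylsilane, CC[Si](Cl)(CC)CC
Why: Weinreb aminolysis of the lactone with the aluminium amide (the tert-butyl ester resists it) frees O27–H, which is silylated at once so that it cannot relactonise.

Step 8
Reactants: 12 tert-butyl (3S,4S)-3-[methoxy(methyl)carbamoyl]-3-(triethylsilyloxy)-4-[(triethylsilyloxy)methyl]hept-6-ynoate
Product: 13 tert-butyl (3S,4S)-3-(chloroacetyl)-3-(triethylsilyloxy)-4-[(triethylsilyloxy)methyl]hept-6-ynoate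
Conditions: ICH2Cl (3 equiv), MeLi·LiBr (3 equiv), THF, −78 °C; AcOH quench
Reagents that add atoms: chloroiodomethane, ClCI
Why: Chloromethyllithium made in situ adds once to the Weinreb amide (chelated tetrahedral adduct, homologation to an α-chloro ketone), which installs C13; the excess covers the acetylenic proton.

Step 9
Reactants: 13 tert-butyl (3S,4S)-3-(chloroacetyl)-3-(triethylsilyloxy)-4-[(triethylsilyloxy)methyl]hept-6-ynoate; 14 methyl acetoacetate
Product: 15 tert-butyl (3S,4S)-3-[3-(methoxycarbonyl)-4-oxopentanoyl]-3-(triethylsilyloxy)-4-[(triethylsilyloxy)methyl]hept-6-ynoate (both epimers at C14)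
Conditions: 14, NaH, THF, 0 °C; then 13, NaI (cat.), 25 °C
Reagents that add atoms: none
Why: SN2 C-alkylation of the acetoacetate enolate by the α-chloro ketone forms C13–C14; the C14 centre is lost again in step 10.

Step 10
Reactants: 15 tert-butyl (3S,4S)-3-[3-(methoxycarbonyl)-4-oxopentanoyl]-3-(triethylsilyloxy)-4-[(triethylsilyloxy)methyl]hept-6-ynoate
Product: 17 methyl (6S)-6-(2-tert-butoxy-2-oxoethyl)-6-[(2S)-1-hydroxypent-4-yn-2-yl]-2-methyl-5-oxo-5,6-dihydro-4H-pyran-3-carboxylate, via desilylated diol diketone 16 (not isolated)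
Conditions: CSA (cat.), MeOH, 0 → 25 °C; then PPTS (cat.), 4 Å MS, CH2Cl2, 25 °C
Reagents that add atoms: none
Why: Mild acid removes both TES groups, the tertiary O19–H adds to the C17 ketone as a six-membered hemiketal and water is lost toward the ester-activated C14 to give the cyclic β-alkoxy enoate (cyclodehydration); non-forcing acid is chosen to outrun Paal–Knorr furan formation, and a reversible O27/C12 hemiketal of 17 is harmless.

Step 11
Reactants: 17 methyl (6S)-6-(2-tert-butoxy-2-oxoethyl)-6-[(2S)-1-hydroxypent-4-yn-2-yl]-2-methyl-5-oxo-5,6-dihydro-4H-pyran-3-carboxylate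
Product: 19 silylene-bridged 3-silyloxy-2H-pyran alkyne (diene C12=C13–C14=C17; O11–Si(t-Bu)2–O27 closes a seven-membered ring through C26, C21, C20, C12), via alkoxysilyl triflate 18 (not isolated)
Conditions: t-Bu2Si(OTf)2, 2,6-lutidine, CH2Cl2, 0 °C; then Et3N, 25 °C
Reagents that add atoms: di-tert-butylsilyl bis(trifluoromethanesulfonate), CC(C)(C)[Si](OS(=O)(=O)C(F)(F)F)(OS(=O)(=O)C(F)(F)F)C(C)(C)C
Why: The primary alcohol is silylated first and the remaining Si–OTf then silylates the C12 ketone intramolecularly under soft enolisation (only C13 can enolise), which creates the diene and ties O27 to O11.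

Step 12
Reactants: 19 silylene-bridged 3-silyloxy-2H-pyran alkyne; 20 pinacolborane
Product: 21 silylene-bridged 3-silyloxy-2H-pyran bearing the E-alkenyl pinacol boronate C23=C24
Conditions: Cp2Zr(H)Cl (10 mol%), Et3N (10 mol%), CH2Cl2, 25 °C
Reagents that add atoms: none
Why: Zirconium-catalysed syn hydroboration of the terminal alkyne places boron on C24 and gives the E-alkene only.

Step 13
Reactants: 21 silylene-bridged 3-silyloxy-2H-pyran bearing the E-alkenyl pinacol boronate
Product: 22 cycloadduct: oxabicyclo[2.2.2]octene (C12, C13=C14, C17, O19, C20, bridge C23–C24) fused to cyclopentane (C12, C20, C21, C22, C23), C24–Bpin anti to O19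
Conditions: PhMe (0.01 M), BHT (cat.), 130 °C, sealed tube
Reagents that add atoms: none
Why: A thermal, concerted, suprafacial intramolecular Diels–Alder reaction joins the s-cis-locked dioxygenated diene C12=C13–C14=C17 to the alkenyl boronate C23=C24, forming C12–C23 and C17–C24. The closest known reactions are the intramolecular cycloadditions of 6-alkenyl-substituted cyclohexa-2,4-dienones and of 2H-pyrans to (oxa)isotwistanes, with alkenyl boronates as established dienophiles. The cyclopentane (C12, C20, C21, C22, C23) closes through the two-atom tether in the bridged five-membered mode by bond C12–C23, and the carbocyclic six-membered ring (C12, C13, C14, C17, C24, C23) closes as the cyclohexene of the [4+2], which completes the oxabicyclo[2.2.2]octene. C12 and C17 are set by the diene face, which is the one that carries C21 because the tether reaches no other; C23 is set by the tether; C24 is set by the E geometry, which puts boron anti to the O19 bridge. The selectivity needed is the relation between C21 and the cage, which reversible oxa-6π opening of the pyran at C20 could erode. The silylene secures it: only the isomer with C26 held next to O11 (and thus cis to C8) can reach the transition state, the other C20 epimer is returned through the dienone, and the same tie turns C22 toward C12 so that the six-membered closure onto C17 is excluded.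

Step 14
Reactants: 22 cycloadduct boronate
Product: 23 C24 alcohol (as 22 with C24–OH in place of boron, same configuration)
Conditions: NaBO3·4H2O, THF/H2O (1:1), 25 °C
Reagents that add atoms: sodium perborate tetrahydrate, O.O.O.O.[Na+].[O-]OB=O
Why: Oxidation of the C–B bond by 1,2-migration with retention gives O25 anti to O19, and the mild perborate spares the enoate and the silylene.

Step 15
Reactants: 23 C24 alcohol
Product: 24 C13–C14 saturated ester (C14–H on the face toward the C23–C24 bridge, C15 syn to O19)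
Conditions: [Ir(cod)(PCy3)(py)]PF6 (15 mol%), H2 (1 atm), CH2Cl2, 25 °C
Reagents that add atoms: none
Why: Hydroxyl-directed hydrogenation, in which the homoallylic C24–OH binds iridium and delivers hydrogen to the alkene face that looks toward C23–C24, sets C14.

Step 16
Reactants: 24 C13–C14 saturated ester
Product: 25 C15,C24 diol
Conditions: LiBH4, MeOH (1 equiv), THF, 0 → 25 °C
Reagents that add atoms: none
Why: Borohydride reduces the methyl ester to the C15 alcohol and leaves the tert-butyl ester and the silylene untouched.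

Step 17
Reactants: 25 C15,C24 diol
Product: 26 O16,O25-dibenzyl ether
Conditions: NaH, BnBr, Bu4NI (cat.), DMF, 0 → 25 °C
Reagents that add atoms: benzyl bromide, BrCc1ccccc1
Why: Williamson etherification protects both hydroxyls as ethers that withstand fluoride, acid, enolate and oxidation chemistry.

Step 18
Reactants: 26 O16,O25-dibenzyl ether
Product: 27 C12,C26 diol (tertiary O11–H and primary O27–H)
Conditions: Bu4NF, AcOH, THF, 25 °C
Reagents that add atoms: none
Why: Buffered fluoride cleaves both Si–O bonds of the silylene, and the tert-butyl ester does not lactonise onto O27.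

Step 19
Reactants: 27 C12,C26 diol
Product: 28 C26 aldehyde (may rest as its lactol with O11–H)
Conditions: (COCl)2, DMSO, CH2Cl2, −78 °C; Et3N, −78 → 0 °C
Reagents that add atoms: none
Why: Swern oxidation converts only the primary alcohol, and a stoichiometric oxidant that is spent before the lactol forms avoids over-oxidation to a bridged lactone.

Step 20
Reactants: 28 C26 aldehyde
Product: 30 γ-lactone aldehyde (O11–C9 lactone closed, C26 aldehyde free), via carboxylic acid 29 (not isolated)
Conditions: CF3CO2H/CH2Cl2 (1:4), 0 → 25 °C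
Reagents that add atoms: none
Why: Acid cleaves the tert-butyl ester and the C9 acid lactonises onto O11–H, now the only alcohol present, which also draws the aldehyde out of its lactol equilibrium.

Step 21
Reactants: 31 (4R)-4-benzyl-3-propanoyl-1,3-oxazolidin-2-one; 32 2,3-dibromoprop-1-ene
Product: 33 (4R)-4-benzyl-3-[(2S)-4-bromo-2-methylpent-4-enoyl]-1,3-oxazolidin-2-one
Conditions: NaHMDS, THF, −78 °C; then 32, −78 → −40 °C
Reagents that add atoms: none
Why: Evans alkylation of the Z enolate away from the benzyl group sets C4.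

Step 22
Reactants: 33 (4R)-4-benzyl-3-[(2S)-4-bromo-2-methylpent-4-enoyl]-1,3-oxazolidin-2-one
Product: 34 methyl (2S)-4-bromo-2-methylpent-4-enoate
Conditions: MeMgBr, MeOH, 0 °C
Reagents that add atoms: methanol, CO
Why: Transesterification with methoxymagnesium bromide removes the auxiliary by exocyclic cleavage without epimerising C4.

Step 23
Reactants: 30 γ-lactone aldehyde; 34 methyl (2S)-4-bromo-2-methylpent-4-enoate
Product: 35 C26 allylic alcohol (C26(OH)–C2(=C1H2)–C3H2–C4H(CH3)–C6O2Me; both C26 epimers)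
Conditions: CrCl2 (divalent chromium, 5 equiv), NiCl2 (2 mol%), DMSO/THF, 25 °C
Reagents that add atoms: none
Why: Nozaki–Hiyama–Kishi coupling, in which the alkenylchromium species adds to the aldehyde only and forms C26–C2 beside lactone and ester; the carbinol configuration is lost in step 24.

Step 24
Reactants: 35 C26 allylic alcohol
Product: 36 α-methylene ketone (C26=O, C2=C1H2)
Conditions: Dess–Martin periodinane, NaHCO3, CH2Cl2, 25 °C
Reagents that add atoms: none
Why: Dess–Martin oxidation of the secondary allylic alcohol gives the C26 ketone under buffered, non-epimerising conditions.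

Step 25
Reactants: 36 α-methylene ketone
Product: 37 keto ester (C26(=O)–C2H(CH3)–C3H2–C4H(CH3)–C6O2Me; both C2 epimers)
Conditions: RhCl(PPh3)3 (10 mol%), H2 (1 atm), PhH/EtOH, 25 °C
Reagents that add atoms: none
Why: Homogeneous hydrogenation saturates the 1,1-disubstituted enone alkene without cleaving the benzyl ethers; C2 arises unselectively and is corrected in step 26.

Step 26
Reactants: 37 keto ester
Product: 39 O16,O25-dibenzyl abyssomicin O, via C2-epimer mixture 38 (not isolated)
Conditions: LiHMDS (3.5 equiv), THF (0.005 M), −78 → 0 °C, substrate added to base; AcOH; then DBU (0.3 equiv), CH2Cl2, 25 °C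
Reagents that add atoms: none
Why: Dieckmann (intramolecular Claisen) condensation, in which ketone and lactone are both enolised by excess base so that the lactone enolate C8 can attack only the C6 ester, closes the eight-membered ring on the cis C20/C21 substituents and ends in the stabilised β-keto lactone enolate; DBU then equilibrates C2 (α to the C26 ketone) toward the cis-2,4-dimethyl isomer, in which both methyl groups should sit pseudo-equatorially.

Step 27
Reactants: 39 O16,O25-dibenzyl abyssomicin O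
Product: 40 abyssomicin O
Conditions: H2 (1 atm), Pd(OH)2/C, EtOAc, 25 °C
Reagents that add atoms: none
Why: Hydrogenolysis removes both benzyl ethers, while the hydrogen-bonded tetrasubstituted enol and the ketone are not reduced.

**Compound list**

1 | pent-4-ynoic acid | C#CCCC(=O)O | starting material
2 | (4S)-4-benzyl-1,3-oxazolidin-2-one | O=C1N[C@@H](Cc2ccccc2)CO1 | starting material
3 | (4S)-4-benzyl-3-(pent-4-ynoyl)-1,3-oxazolidin-2-one | C#CCCC(=O)N1[C@@H](Cc2ccccc2)COC1=O | intermediate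
4 | tert-butyl bromoacetate | CC(C)(C)OC(=O)CBr | starting material
5 | tert-butyl (3R)-3-{[(4S)-4-benzyl-2-oxo-1,3-oxazolidin-3-yl]carbonyl}hex-5-ynoate | CC(C)(C)OC(=O)C[C@@H](CC#C)C(=O)N1[C@@H](Cc2ccccc2)COC1=O | intermediate
6 | tert-butyl (3R)-3-(hydroxymethyl)hex-5-ynoate | CC(C)(C)OC(=O)C[C@@H](CC#C)CO | intermediate
7 | (4R)-4-(prop-2-yn-1-yl)oxolan-2-one | O=C1C[C@@H](CC#C)CO1 | intermediate
8 | (3R,4S)-3-hydroxy-4-(prop-2-yn-1-yl)oxolan-2-one | O=C1[C@H](O)[C@@H](CC#C)CO1 | intermediate
9 | (3R,4S)-4-(prop-2-yn-1-yl)-3-(triethylsilyloxy)oxolan-2-one | O=C1[C@H](O[Si](CC)(CC)CC)[C@@H](CC#C)CO1 | intermediate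
10 | tert-butyl 2-[(3S,4S)-2-oxo-4-(prop-2-yn-1-yl)-3-(triethylsilyloxy)oxolan-3-yl]acetate | O=C1[C@](O[Si](CC)(CC)CC)(CC(=O)OC(C)(C)C)[C@@H](CC#C)CO1 | intermediate
11 | tert-butyl (3S,4S)-4-(hydroxymethyl)-3-[methoxy(methyl)carbamoyl]-3-(triethylsilyloxy)hept-6-ynoate | CON(C)C(=O)[C@](O[Si](CC)(CC)CC)(CC(=O)OC(C)(C)C)[C@@H](CC#C)CO | intermediate
12 | tert-butyl (3S,4S)-3-[methoxy(methyl)carbamoyl]-3-(triethylsilyloxy)-4-[(triethylsilyloxy)methyl]hept-6-ynoate | CON(C)C(=O)[C@](O[Si](CC)(CC)CC)(CC(=O)OC(C)(C)C)[C@@H](CC#C)CO[Si](CC)(CC)CC | intermediate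
13 | tert-butyl (3S,4S)-3-(chloroacetyl)-3-(triethylsilyloxy)-4-[(triethylsilyloxy)methyl]hept-6-ynoate | ClCC(=O)[C@](O[Si](CC)(CC)CC)(CC(=O)OC(C)(C)C)[C@@H](CC#C)CO[Si](CC)(CC)CC | intermediate
14 | methyl acetoacetate | CC(=O)CC(=O)OC | starting material
15 | tert-butyl (3S,4S)-3-[3-(methoxycarbonyl)-4-oxopentanoyl]-3-(triethylsilyloxy)-4-[(triethylsilyloxy)methyl]hept-6-ynoate, both C14 epimers | CC(=O)C(C(=O)OC)CC(=O)[C@](O[Si](CC)(CC)CC)(CC(=O)OC(C)(C)C)[C@@H](CC#C)CO[Si](CC)(CC)CC | intermediate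
16 | tert-butyl (3S,4S)-3-hydroxy-4-(hydroxymethyl)-3-[3-(methoxycarbonyl)-4-oxopentanoyl]hept-6-ynoate | CC(=O)C(C(=O)OC)CC(=O)[C@](O)(CC(=O)OC(C)(C)C)[C@@H](CC#C)CO | intermediate
17 | methyl (6S)-6-(2-tert-butoxy-2-oxoethyl)-6-[(2S)-1-hydroxypent-4-yn-2-yl]-2-methyl-5-oxo-5,6-dihydro-4H-pyran-3-carboxylate | CC1=C(C(=O)OC)CC(=O)[C@](CC(=O)OC(C)(C)C)([C@@H](CC#C)CO)O1 | intermediate
18 | O27-[di-tert-butyl(trifluoromethanesulfonyloxy)silyl] ether of 17 | CC1=C(C(=O)OC)CC(=O)[C@](CC(=O)OC(C)(C)C)([C@@H](CC#C)CO[Si](OS(=O)(=O)C(F)(F)F)(C(C)(C)C)C(C)(C)C)O1 | intermediate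
19 | silylene-bridged 3-silyloxy-2H-pyran alkyne: pyran O19, C20, C12=C13, C14=C17; C20 bears CH2CO2t-Bu and C21; C14 CO2Me; C17 Me; O11–Si(t-Bu)2–O27–C26H2–C21 ring; C21 bears CH2C≡CH | CC(C)(C)OC(=O)C[C@@]12C(O[Si](C(C)(C)C)(C(C)(C)C)OC[C@@H]1CC#C)=CC(C(=O)OC)=C(C)O2 | intermediate
20 | pinacolborane | B1OC(C)(C)C(C)(C)O1 | starting material
21 | as 19 with C21 bearing CH2–CH=CH–Bpin (E), the cycloaddition precursor | CC(C)(C)OC(=O)C[C@@]12C(O[Si](C(C)(C)C)(C(C)(C)C)OC[C@@H]1C/C=C/B3OC(C)(C)C(C)(C)O3)=CC(C(=O)OC)=C(C)O2 | intermediate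
22 | cycloadduct: oxabicyclo[2.2.2]octene (C12, C13=C14, C17, O19, C20, bridge C23–C24) fused to cyclopentane (C12, C20, C21, C22, C23); C24 Bpin anti to O19; C14 CO2Me; C17 Me; C20 CH2CO2t-Bu; O11–Si(t-Bu)2–O27–C26 bridge | CC(C)(C)OC(=O)C[C@@]12O[C@@]3(C)C(C(=O)OC)=C[C@]1(O[Si](C(C)(C)C)(C(C)(C)C)OC4)[C@@H](C[C@H]24)[C@@H]3B5OC(C)(C)C(C)(C)O5 | intermediate
23 | as 22 with C24–OH in place of Bpin | CC(C)(C)OC(=O)C[C@@]12O[C@@]3(C)C(C(=O)OC)=C[C@]1(O[Si](C(C)(C)C)(C(C)(C)C)OC4)[C@@H](C[C@H]24)[C@@H]3O | intermediate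
24 | as 23 with C13–C14 saturated, C14 CO2Me syn to O19 | CC(C)(C)OC(=O)C[C@@]12O[C@@]3(C)[C@@H](C(=O)OC)C[C@]1(O[Si](C(C)(C)C)(C(C)(C)C)OC4)[C@@H](C[C@H]24)[C@@H]3O | intermediate
25 | as 24 with C15H2OH (C15,C24 diol) | CC(C)(C)OC(=O)C[C@@]12O[C@@]3(C)[C@@H](CO)C[C@]1(O[Si](C(C)(C)C)(C(C)(C)C)OC4)[C@@H](C[C@H]24)[C@@H]3O | intermediate
26 | as 25 with O16 and O25 benzylated | CC(C)(C)OC(=O)C[C@@]12O[C@@]3(C)[C@@H](COCc5ccccc5)C[C@]1(O[Si](C(C)(C)C)(C(C)(C)C)OC4)[C@@H](C[C@H]24)[C@@H]3OCc1ccccc1 | intermediate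
27 | as 26 without the silylene: C12–OH and C26H2–OH | CC(C)(C)OC(=O)C[C@@]12O[C@@]3(C)[C@@H](COCc5ccccc5)C[C@]1(O)[C@@H](C[C@H]2CO)[C@@H]3OCc1ccccc1 | intermediate
28 | as 27 with C26 aldehyde | CC(C)(C)OC(=O)C[C@@]12O[C@@]3(C)[C@@H](COCc5ccccc5)C[C@]1(O)[C@@H](C[C@H]2C=O)[C@@H]3OCc1ccccc1 | intermediate
29 | as 28 with free C9 carboxylic acid | OC(=O)C[C@@]12O[C@@]3(C)[C@@H](COCc5ccccc5)C[C@]1(O)[C@@H](C[C@H]2C=O)[C@@H]3OCc1ccccc1 | intermediate
30 | γ-lactone aldehyde: lactone C8–C9(=O)–O11–C12–C20, C26 aldehyde, O16 and O25 benzylated | O=C6C[C@@]12O[C@@]3(C)[C@@H](COCc5ccccc5)C[C@]1(O6)[C@@H](C[C@H]2C=O)[C@@H]3OCc1ccccc1 | intermediate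
31 | (4R)-4-benzyl-3-propanoyl-1,3-oxazolidin-2-one | CCC(=O)N1[C@H](Cc2ccccc2)COC1=O | starting material
32 | 2,3-dibromoprop-1-ene | C=C(Br)CBr | starting material
33 | (4R)-4-benzyl-3-[(2S)-4-bromo-2-methylpent-4-enoyl]-1,3-oxazolidin-2-one | C=C(Br)C[C@H](C)C(=O)N1[C@H](Cc2ccccc2)COC1=O | intermediate
34 | methyl (2S)-4-bromo-2-methylpent-4-enoate | COC(=O)[C@@H](C)CC(Br)=C | intermediate
35 | as 30 with C26H(OH)–C2(=CH2)–C3H2–C4H(CH3)–CO2Me, both C26 epimers | O=C6C[C@@]12O[C@@]3(C)[C@@H](COCc5ccccc5)C[C@]1(O6)[C@@H](C[C@H]2C(O)C(=C)C[C@H](C)C(=O)OC)[C@@H]3OCc1ccccc1 | intermediate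
36 | as 35 with C26 ketone (α-methylene ketone) | O=C6C[C@@]12O[C@@]3(C)[C@@H](COCc5ccccc5)C[C@]1(O6)[C@@H](C[C@H]2C(=O)C(=C)C[C@H](C)C(=O)OC)[C@@H]3OCc1ccccc1 | intermediate
37 | as 36 with C2H(CH3), both C2 epimers | O=C6C[C@@]12O[C@@]3(C)[C@@H](COCc5ccccc5)C[C@]1(O6)[C@@H](C[C@H]2C(=O)C(C)C[C@H](C)C(=O)OC)[C@@H]3OCc1ccccc1 | intermediate
38 | O16,O25-dibenzyl abyssomicin O as C2-epimer mixture | CC1C[C@H](C)/C(O)=C2/C(=O)O[C@]34C[C@H](COCc6ccccc6)[C@]5(C)O[C@]23[C@@H](C[C@H]4[C@@H]5OCc7ccccc7)C1=O | intermediate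
39 | O16,O25-dibenzyl abyssomicin O | C[C@@H]1C[C@H](C)/C(O)=C2/C(=O)O[C@]34C[C@H](COCc6ccccc6)[C@]5(C)O[C@]23[C@@H](C[C@H]4[C@@H]5OCc7ccccc7)C1=O | intermediate
40 | abyssomicin O | C[C@@H]1C[C@H](C)/C(O)=C2/C(=O)O[C@]34C[C@H](CO)[C@]5(C)O[C@]23[C@@H](C[C@H]4[C@@H]5O)C1=O | target

**Step count and risks**

Total: 27 steps. Longest linear sequence: 25 steps (steps 1–20 and 23–27); steps 21–22 make the side-chain fragment.

Steps most likely to fail:

1. Step 13. The cycloaddition with the weakly activated alkenyl boronate may be slower than thermal decay of the silyl dienol ether or than escape through the ring-opened dienone. The fallback changes the activating group and the way O25 is introduced. It sets out from alkyne 19. Hydrozirconation with Cp2Zr(H)Cl and CuBr·SMe2-catalysed acylation with acetyl chloride should give the E-methyl enone F1. This far more reactive dienophile should cyclise at 60–80 °C in toluene to the C24 acetyl cycloadduct F2, with the acetyl group where boron would have been. Baeyer–Villiger oxidation (CF3CO3H, Na2HPO4, CH2Cl2) migrates C24 with retention to the C24 acetate F3, and K2CO3 in MeOH returns the route at alcohol 23.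

2. Step 26. The eight-membered Claisen closure may lose out to oligomerisation, or to a six-membered closure of the C2 enolate onto the lactone carbonyl if enolisation is incomplete, and the C2 equilibrium may not favour the wanted epimer. The fallback reverses the order of the two bonds and closes the ring without base at C26–C2. It sets out from 30 and 34. Compound 30 is protected as the dimethyl acetal F6 (HC(OMe)3, PPTS). Its lactone enolate (LiHMDS, −78 °C) is added to (2S)-4-bromo-2-methylpent-4-enal F7 (from 34 with DIBAL-H at −78 °C) to give the aldol adduct F8. Dess–Martin oxidation gives the β-keto lactone F9, and aqueous acid unveils the keto aldehyde F10. An intramolecular Nozaki–Hiyama–Kishi reaction (CrCl2, NiCl2 cat., DMSO, high dilution) closes the ring to the allylic alcohol F11. MnO2 gives the ring α-methylene ketone F12, and hydrogenation over RhCl(PPh3)3 (with DBU if the kinetic C2 epimer prevails) returns the route at 39.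

3. Step 10. The 1,4-diketone may close to a furan (Paal–Knorr), or the O27/C12 hemiketal may dehydrate, faster than the wanted enol-ether closure. The fallback never forms a 1,4-diketone and sets out from chloro ketone 13. Methyl (triphenylphosphoranylidene)acetate (2 equiv) is alkylated by 13 to the phosphorane F4. A ketene Wittig reaction (AcCl, Et3N) gives the 2-substituted buta-2,3-dienoate F5. CSA in MeOH removes the TES groups, and the tertiary O19–H then adds to the central allene carbon (Et3N, six-membered oxa-Michael closure) with isomerisation to the conjugated enol ether, which returns the route at 17.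

**Further compounds**

F1 | step 13 | as 19 with C21 bearing CH2–CH=CH–C(=O)CH3 (E) | CC(C)(C)OC(=O)C[C@@]12C(O[Si](C(C)(C)C)(C(C)(C)C)OC[C@@H]1C/C=C/C(C)=O)=CC(C(=O)OC)=C(C)O2
F2 | step 13 | as 22 with C24 acetyl in place of Bpin | CC(C)(C)OC(=O)C[C@@]12O[C@@]3(C)C(C(=O)OC)=C[C@]1(O[Si](C(C)(C)C)(C(C)(C)C)OC4)[C@@H](C[C@H]24)[C@@H]3C(C)=O
F3 | step 13 | as 22 with C24 acetate in place of Bpin | CC(C)(C)OC(=O)C[C@@]12O[C@@]3(C)C(C(=O)OC)=C[C@]1(O[Si](C(C)(C)C)(C(C)(C)C)OC4)[C@@H](C[C@H]24)[C@@H]3OC(C)=O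
F4 | step 10 | phosphorane from 13: C13H2–C14(=PPh3)–CO2Me | COC(=O)C(=P(c1ccccc1)(c1ccccc1)c1ccccc1)CC(=O)[C@](O[Si](CC)(CC)CC)(CC(=O)OC(C)(C)C)[C@@H](CC#C)CO[Si](CC)(CC)CC
F5 | step 10 | allenoate: C13H2–C14(CO2Me)=C17=C18H2 | C=C=C(C(=O)OC)CC(=O)[C@](O[Si](CC)(CC)CC)(CC(=O)OC(C)(C)C)[C@@H](CC#C)CO[Si](CC)(CC)CC
F6 | step 26 | dimethyl acetal of 30 | O=C6C[C@@]12O[C@@]3(C)[C@@H](COCc5ccccc5)C[C@]1(O6)[C@@H](C[C@H]2C(OC)OC)[C@@H]3OCc1ccccc1
F7 | step 26 | (2S)-4-bromo-2-methylpent-4-enal | O=C[C@@H](C)CC(Br)=C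
F8 | step 26 | aldol adduct: C8 of F6 bearing C6H(OH)–C4H(CH3)–C3H2–C2(Br)=CH2 | O=C6C(C(O)[C@@H](C)CC(Br)=C)[C@@]12O[C@@]3(C)[C@@H](COCc5ccccc5)C[C@]1(O6)[C@@H](C[C@H]2C(OC)OC)[C@@H]3OCc1ccccc1
F9 | step 26 | β-keto lactone acetal (C6 ketone) | O=C6C(C(=O)[C@@H](C)CC(Br)=C)[C@@]12O[C@@]3(C)[C@@H](COCc5ccccc5)C[C@]1(O6)[C@@H](C[C@H]2C(OC)OC)[C@@H]3OCc1ccccc1
F10 | step 26 | β-keto lactone with free C26 aldehyde | O=C6C(C(=O)[C@@H](C)CC(Br)=C)[C@@]12O[C@@]3(C)[C@@H](COCc5ccccc5)C[C@]1(O6)[C@@H](C[C@H]2C=O)[C@@H]3OCc1ccccc1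
F11 | step 26 | ring-closed allylic alcohol: eight-membered ring with C26H(OH) and C2=C1H2 | C=C1C[C@H](C)/C(O)=C2/C(=O)O[C@]34C[C@H](COCc6ccccc6)[C@]5(C)O[C@]23[C@@H](C[C@H]4[C@@H]5OCc7ccccc7)C1O
F12 | step 26 | ring α-methylene ketone: C26=O and C2=C1H2 | C=C1C[C@H](C)/C(O)=C2/C(=O)O[C@]34C[C@H](COCc6ccccc6)[C@]5(C)O[C@]23[C@@H](C[C@H]4[C@@H]5OCc7ccccc7)C1=O
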